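## Structural features

The target is a 2,3-dihydroflavonol, that is a chroman-4-one in which the benzene ring A is fused to the oxygen heterocycle ring C, with a 4-hydroxyphenyl group (ring B) on C2 and a hydroxyl on C3. Ring A is fully substituted, with O1 on C8a, the C4 carbonyl on C4a, hydroxyls on C5 and C7 and 3-methylbut-2-enyl (prenyl) groups on C6 and C8, so that before ring C exists it is a symmetric 3,5-diprenylated acylphloroglucinol with two equivalent ortho oxygens. The only stereocentres are the neighbouring C2 and C3, both R, which places aryl and hydroxyl trans and both equatorial on ring C. Three parts are fragile: the two prenyl double bonds, each ortho to a phenol (acid can close them to dimethylchromans, and electrophilic oxidants, osmium reagents and hydrogenation are excluded); the α-hydroxy ketone C3–C4 (base and air lead to the flavonol, and enolisation would scramble C3); and the benzylic ether bond O1–C2, which can open to a para-quinone methide because ring B carries a para hydroxyl. The real difficulty is therefore not the skeleton but the absolute configuration at C3 together with a clean 2,3-trans relationship, in a molecule that tolerates neither alkene-oxidising reagents nor harsh deprotection. The key step exploits two features: C3 is the α-carbon of an α-hydroxy aryl ketone (C4 attached to C4a of ring A) and hence a natural enediolate donor, and C2 is a para-oxygenated benzylic carbinol carbon whose configuration can be corrected when the O1–C2 bond is formed. An aldol union of C2 with C3 thus has to control C3 only.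

## Logic of the disconnections

12 to 9. The O1–C2 bond of ring C is cut, together with the four O–CH2 acetal bonds that serve as protection in 9. C2 is benzylic and para to the ring B oxygen, so this is the one C–O bond that forms and re-forms easily (through 10 and 11). The cut opens ring C without touching C3 and leads back to an acyclic diol in which either ortho oxygen can become O1. The gain is the loss of ring C and of any need to set C2 beforehand. The forward step must free four phenols beside two ortho prenyl groups and reach the trans isomer under thermodynamic control without enolising C3.

9 to 6 and 8. The C2–C3 bond of the propanone chain (C3–C2 of 12) is cut. This is an aldol retron in which 6 is the donor and 8 the acceptor. The cut divides the molecule into its ring A and ring B halves and reduces the stereochemical problem to one centre. The forward step needs a catalyst that selects one face of the enediolate of 6 and favours cross-aldol over self-aldol.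

6 to 4. The C–O bond at the hydroxymethyl carbon is cut, which leaves a methyl ketone. The forward step is an oxidation through 5 and must not touch the prenyl double bonds.

4 to 3. The three O–CH2 bonds of the acetal groups are cut. Protection is needed because free phenols would quench both the enolate and the zinc catalyst. The forward step must alkylate on oxygen, including the hydrogen-bonded ortho hydroxyls.

3 to 1 and 2. The two aryl–CH2 bonds at the free ring positions are cut. This puts both prenyl groups on at the cheapest point of the route and leads back to two commercial compounds. The forward step must alkylate on carbon, twice and not more.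

8 to 7. One O–CH2 bond is cut; the forward step is a simple phenol protection.

## Other disconnections considered

Alternative 1: The cut goes through both bonds that tie ring C to ring A, O1–C8a and C4–C4a, so that ring A becomes an aryne and the C2–C3–C4 chain with ring B becomes an anti-configured β-hydroxy ester. In the forward key step CsF would set the aryne free from 3,5-bis(methoxymethoxy)-2,4-bis(3-methylbut-2-enyl)-6-(trimethylsilyl)phenyl trifluoromethanesulfonate A2. The alkoxide of methyl (2R,3R)-3-hydroxy-2-(methoxymethoxy)-3-[4-(methoxymethoxy)phenyl]propanoate A3 would add at C8a, the aryne carbon remote from the C5 oxygen. The aryl anion left at C4a would then attack the ester to give 3,5,7,4'-tetra-O-methoxymethyl-6,8-diprenylaromadendrin A1. In its favour, both stereocentres of A1 would come from an acyclic anti-glycolate aldol and be carried into ring C with retention, since no bond at C2 or C3 is broken. The union is also highly convergent, and the alkoxy group next to the aryne steers the addition the right way. Against it here, A2 is a hexasubstituted silyl aryl triflate that is not reachable from an acylphloroglucinol in a few steps. An aryne can also undergo ene reactions with the prenyl double bonds of a second molecule. The β-alkoxide of A3 can fragment by retro-aldol or epimerise C3 under basic fluoride. Aliphatic alkoxides are weaker aryne partners than the phenoxides and stabilised carbanions for which this type of annulation is established. In comparison, this plan is the better one on stereochemical definition at C2, which would be fixed kinetically and not by equilibration. On mechanism it stands further from its precedent than the zinc aldol does. On step economy it is clearly longer, because A2 and A3 each need a multi-step preparation of their own. The acid removal of the four acetal groups of A1 is equal to the last step of the chosen plan, and C2 could equilibrate there as well.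

Alternative 2: The cut removes the two prenyl–ring bonds, C6–C1'' and C8–C1''', and moves each prenyl group to the neighbouring oxygen as a 1,1-dimethylallyl ether. In the forward key step (2R,3R)-3-(methoxymethoxy)-2-[4-(methoxymethoxy)phenyl]-5,7-bis(2-methylbut-3-en-2-yloxy)-2,3-dihydrochromen-4-one A5 would be heated with Eu(fod)3 [tris(6,6,7,7,8,8,8-heptafluoro-2,2-dimethyloctane-3,5-dionato)europium]. The O5 group of A5, activated by chelation of europium between O5 and the C4 carbonyl, should migrate first to C6, and the O7 group then to C8, the only ortho position left. Each [3,3] shift inverts the allyl unit, so the product would be 3,4'-di-O-methoxymethyl-6,8-diprenylaromadendrin A4 with two normal prenyl groups. In its favour, the prenyl groups arrive late and with positional control, so the unselective double C-alkylation of step 1 is avoided; on that point this plan is the better one. The acid-sensitive prenyl groups also see fewer steps. Against it here, the disconnection does not address C2 and C3 at all, so the core of A5 still needs its own asymmetric synthesis. Two tertiary aryl ethers must be made, one of them on the hydrogen-bonded O5, usually by propargylation and semi-hydrogenation. If the O7 group of A5 moves to C6 first, the O5 group is forced onto a Claisen–Cope path that would leave a 1,1-dimethylallyl group at C8. Heating the free 5-hydroxy ketone released by the first shift with a Lewis acid also risks chroman formation and opening of ring C. In comparison, this plan solves the ring A problem more elegantly on the structural side. Mechanistically each shift is well founded, but the ordering is the weak point. In step count it is clearly longer, because it adds ether formation and rearrangement to a core synthesis that is itself about as long as the chosen route. The last acid deprotection, here of A4, is equal in both plans.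

Alternative 3: The cut is the C3–C4 bond, and ring C is closed by an intramolecular crossed benzoin reaction. In the forward key step 2,4-bis(methoxymethoxy)-6-[1-[4-(methoxymethoxy)phenyl]-2-oxoethoxy]-3,5-bis(3-methylbut-2-enyl)benzaldehyde A7 would be treated with a chiral triazolium salt and a base. The carbene should turn the ring A formyl group into an acyl anion equivalent that adds to the side-chain aldehyde. Because the α-aryl-α-aryloxy aldehyde centre of A7 (the future C2) epimerises quickly, both epimers could be funnelled to 5,7,4'-tri-O-methoxymethyl-6,8-diprenylaromadendrin A6. In its favour, ring C and C3 would be made in one organocatalytic step without acid, the 3-hydroxyl of A6 would emerge free, and one catalyst would control both centres. On the point of closing the ring and setting the stereochemistry in one operation it is the better plan. Against it here, the carbene should prefer the unhindered aliphatic aldehyde of A7 over the electron-rich, doubly ortho-substituted aryl aldehyde. That preference would exchange the roles of the two carbonyl groups and place the ketone at C3 and the hydroxyl at C4. A7 is also an enolisable, oxidation-prone aldehyde that must be built on a hindered phenol by an alkylation, reduction and oxidation sequence. The cis/trans outcome would depend on kinetic diastereoselection, and benzoin reversibility could erode it. In comparison, ring A needs the same double prenylation, so the two plans are equal there, and equal again in the final acid deprotection, here of A6. The step count is similar or slightly higher. The mechanistic uncertainty lies in which aldehyde becomes the acyl anion, whereas in the chosen plan only one partner can enolise.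

Key step: step 5

Remarks on the chemistry:
- Configuration check: in 9 the ketone α-carbon is R, the same spatial arrangement as C3 of 12, and the carbinol carbon is S, the opposite of C2 of 12. The structures of 6, 8 and 9 are consistent with the plan, but the closure must invert or equilibrate C2.
- Design choice: thermodynamic closure in the deprotection step is preferred to a Mitsunobu closure, which would need one selectively freed ortho phenol and would have to tell two secondary hydroxyls apart.
- Facial sense: the route is written for the ligand antipode that gives the (2R,3S) adduct with 6; whichever that is, nothing else changes.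
- Phenoxide salts formed by simple deprotonation are treated as the reacting forms of the numbered phenols; the preformed potassium enolate of step 3 has its own number.

## Route

Step 1
Reactants: 1 2,4,6-trihydroxyacetophenone; 2 1-bromo-3-methylbut-2-ene (prenyl bromide)
Product: 3 1-[2,4,6-trihydroxy-3,5-bis(3-methylbut-2-enyl)phenyl]ethanone
Conditions: KOH (10% aq.), 2 (2.2 equiv in all, slow addition), 0 °C to rt
Reagents that add atoms: 1-bromo-3-methylbut-2-ene (second equivalent of 2), CC(C)=CCBr
Why: C-alkylation of an acylphloroglucinol phenoxide in water, where solvation of the oxygens directs the soft allylic halide to the two free ring carbons, so that two molecules of 2 are taken up; the acetyl group tempers the ring enough that controlled stoichiometry should stop at two prenyl groups.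

Step 2
Reactants: 3 1-[2,4,6-trihydroxy-3,5-bis(3-methylbut-2-enyl)phenyl]ethanone
Product: 4 1-[2,4,6-tris(methoxymethoxy)-3,5-bis(3-methylbut-2-enyl)phenyl]ethanone
Conditions: NaH (3.3 equiv), MOMCl (3.5 equiv), DMF, 0 °C to rt
Reagents that add atoms: chloromethyl methyl ether (MOMCl), COCCl
Why: Williamson-type O-alkylation by a hard, oxocarbenium-like electrophile, which goes to oxygen and not to the fully substituted ring carbons; NaH is used because the hydrogen-bonded ortho hydroxyls resist alkylation under amine bases.

Step 3
Reactants: 4 1-[2,4,6-tris(methoxymethoxy)-3,5-bis(3-methylbut-2-enyl)phenyl]ethanone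
Product: 6 2-hydroxy-1-[2,4,6-tris(methoxymethoxy)-3,5-bis(3-methylbut-2-enyl)phenyl]ethanone, via potassium enolate 5 (not isolated)
Conditions: KN(SiMe3)2, THF, −78 °C; then 2-(phenylsulfonyl)-3-phenyloxaziridine, −78 °C; AcOH quench
Reagents that add atoms: 2-(phenylsulfonyl)-3-phenyloxaziridine, O=S(=O)(c1ccccc1)N1OC1c1ccccc1
Why: Enolate α-hydroxylation with an N-sulfonyloxaziridine: the acetyl methyl is the only acidic site and the enolate carbon of 5 attacks the oxaziridine oxygen. The potassium counter-ion and low temperature disfavour addition of the enolate to the sulfonimine by-product, and the prenyl alkenes should not be epoxidised by this reagent at −78 °C.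

Step 4
Reactants: 7 4-hydroxybenzaldehyde
Product: 8 4-(methoxymethoxy)benzaldehyde
Conditions: MOMCl, K2CO3, acetone, 0 °C to rt
Reagents that add atoms: chloromethyl methyl ether (MOMCl), COCCl
Why: O-alkylation of an unhindered, acidic phenol; protection is needed because a free phenol would protonate the zinc catalyst of step 5.

Step 5
Reactants: 6 2-hydroxy-1-[2,4,6-tris(methoxymethoxy)-3,5-bis(3-methylbut-2-enyl)phenyl]ethanone; 8 4-(methoxymethoxy)benzaldehyde
Product: 9 (2R,3S)-2,3-dihydroxy-3-[4-(methoxymethoxy)phenyl]-1-[2,4,6-tris(methoxymethoxy)-3,5-bis(3-methylbut-2-enyl)phenyl]propan-1-one
Conditions: ProPhenol [2,6-bis[[2-(hydroxydiphenylmethyl)pyrrolidin-1-yl]methyl]-4-methylphenol] (10 mol %, antipode chosen for the 2R,3S adduct), Et2Zn (20 mol %), 4 Å MS, THF, −35 °C; 8 in excess (1.5 equiv)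
Reagents that add atoms: none
Why: Et2Zn and the ligand form a dinuclear zinc complex with loss of ethane; its basic site deprotonates the hydroxyl and then the α-carbon of 6, giving a catalyst-bound, five-membered chelated zinc enediolate that bridges the two zinc atoms, while 8 binds at the second zinc, is attacked by the enediolate carbon, and the aldolate is released by proton transfer from the next molecule of 6. The closest known reaction type is the direct catalytic asymmetric aldol of 2-hydroxyacetophenones with aldehydes under dinuclear zinc–ProPhenol catalysis, which gives syn-1,2-diols; aryl aldehydes are a less explored acceptor class there. No ring is closed and one skeletal bond is formed, C2–C3 of the propanone chain, which becomes C3–C2 of 12. The ketone α-carbon (C2 of 9, later C3 of 12) should become R because the diarylprolinol pocket leaves only one face of the chelated enediolate open to the zinc-bound aldehyde. The carbinol carbon (C3 of 9, later C2 of 12) should become S through the syn-selective arrangement of aldehyde and Z-enediolate, but this centre is corrected later and an anti adduct with the same α-configuration would converge on the same product. The selectivity that matters is therefore enantiofacial at the enediolate carbon, plus cross- over self-aldol: 8 has no α-hydrogen, and the carbonyl of 6 is shielded by two ortho methoxymethoxy groups and two flanking prenyl groups, so self-condensation of either partner should not compete. The two ortho oxygens also twist the carbonyl out of the ring plane and offer an extra zinc-binding site, as in the ortho-alkoxy donors that suit this aldol best, and the low temperature is kept to limit retro-aldol equilibration of the electron-rich adduct.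

Step 6
Reactants: 9 (2R,3S)-2,3-dihydroxy-3-[4-(methoxymethoxy)phenyl]-1-[2,4,6-tris(methoxymethoxy)-3,5-bis(3-methylbut-2-enyl)phenyl]propan-1-one
Product: 12 6,8-diprenylaromadendrin [(2R,3R)-3,5,7-trihydroxy-2-(4-hydroxyphenyl)-6,8-bis(3-methylbut-2-enyl)-2,3-dihydrochromen-4-one], via open-chain hexol 10 (not isolated), via para-quinone methide 11 (not isolated)
Conditions: aq. HCl (3 M), MeOH, 40 °C
Reagents that add atoms: none
Why: Acid-catalysed acetal exchange with methanol frees the four phenols (10); the para-hydroxybenzylic alcohol then ionises reversibly to the O-protonated form of 11, and an ortho phenol oxygen of ring A adds to the benzylic carbon in a six-membered closure, the reaction type known from the acid-mediated cyclisation of 2'-oxygenated chalcone epoxides and of para-oxygenated 1,3-diarylpropane-1,2-diols to dihydroflavonols and flavan-3-ols. C3 is not involved and should stay R; because the O1–C2 bond of a 4'-hydroxyflavanonol can reopen under the same conditions, C2 should settle in the more stable diequatorial 2,3-trans arrangement, which is R.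

## Compound list

1 | 2,4,6-trihydroxyacetophenone | CC(=O)c1c(O)cc(O)cc1O | starting material
2 | 1-bromo-3-methylbut-2-ene (prenyl bromide) | CC(C)=CCBr | starting material
3 | 1-[2,4,6-trihydroxy-3,5-bis(3-methylbut-2-enyl)phenyl]ethanone | CC(C)=CCc1c(O)c(CC=C(C)C)c(O)c(C(C)=O)c1O | intermediate
4 | 1-[2,4,6-tris(methoxymethoxy)-3,5-bis(3-methylbut-2-enyl)phenyl]ethanone | CC(C)=CCc1c(OCOC)c(CC=C(C)C)c(OCOC)c(C(C)=O)c1OCOC | intermediate
5 | potassium 1-[2,4,6-tris(methoxymethoxy)-3,5-bis(3-methylbut-2-enyl)phenyl]ethenolate (formed in the flask, not isolated) | [K+].[O-]C(=C)c1c(OCOC)c(CC=C(C)C)c(OCOC)c(CC=C(C)C)c1OCOC | intermediate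
6 | 2-hydroxy-1-[2,4,6-tris(methoxymethoxy)-3,5-bis(3-methylbut-2-enyl)phenyl]ethanone | CC(C)=CCc1c(OCOC)c(CC=C(C)C)c(OCOC)c(C(=O)CO)c1OCOC | intermediate
7 | 4-hydroxybenzaldehyde | O=Cc1ccc(O)cc1 | starting material
8 | 4-(methoxymethoxy)benzaldehyde | COCOc1ccc(C=O)cc1 | intermediate
9 | (2R,3S)-2,3-dihydroxy-3-[4-(methoxymethoxy)phenyl]-1-[2,4,6-tris(methoxymethoxy)-3,5-bis(3-methylbut-2-enyl)phenyl]propan-1-one | CC(C)=CCc1c(OCOC)c(CC=C(C)C)c(OCOC)c(C(=O)[C@H](O)[C@@H](O)c2ccc(OCOC)cc2)c1OCOC | intermediate
10 | (2R,3S)-2,3-dihydroxy-3-(4-hydroxyphenyl)-1-[2,4,6-trihydroxy-3,5-bis(3-methylbut-2-enyl)phenyl]propan-1-one (formed in the flask, not isolated) | CC(C)=CCc1c(O)c(CC=C(C)C)c(O)c(C(=O)[C@H](O)[C@@H](O)c2ccc(O)cc2)c1O | intermediate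
11 | 4-[(2R)-2-hydroxy-3-oxo-3-[2,4,6-trihydroxy-3,5-bis(3-methylbut-2-enyl)phenyl]propylidene]cyclohexa-2,5-dien-1-one (formed in the flask, reacts as its O-protonated form, not isolated) | CC(C)=CCc1c(O)c(CC=C(C)C)c(O)c(C(=O)[C@H](O)C=C2C=CC(=O)C=C2)c1O | intermediate
12 | 6,8-diprenylaromadendrin, (2R,3R)-3,5,7-trihydroxy-2-(4-hydroxyphenyl)-6,8-bis(3-methylbut-2-enyl)-2,3-dihydrochromen-4-one | CC(C)=CCc1c(O)c(CC=C(C)C)c2c(c1O)C(=O)[C@H](O)[C@@H](c1ccc(O)cc1)O2 | target

## Step count and least certain steps

Total: 6 steps. Longest linear sequence: 5 steps (steps 1, 2, 3, 5 and 6); the aldehyde branch adds step 4.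

Step 5 (key step). The most likely failure is low conversion together with erosion of enantiofacial control. The adduct of an electron-rich aryl aldehyde can revert by retro-aldol, and a ketone that is twisted out of conjugation enolises more slowly, so the catalysed path may not outrun the reverse reaction. The fallback sets out from 4 and 8 and returns at 12. A Claisen–Schmidt condensation of 4 with 8 (KOH, EtOH, rt) should give the chalcone (E)-3-[4-(methoxymethoxy)phenyl]-1-[2,4,6-tris(methoxymethoxy)-3,5-bis(3-methylbut-2-enyl)phenyl]prop-2-en-1-one F1. A Juliá–Colonna epoxidation (poly-L-leucine, urea–H2O2, DBU, THF) uses a nucleophilic peroxide that attacks only the enone and leaves the prenyl alkenes alone. It should give [(2R,3S)-3-[4-(methoxymethoxy)phenyl]oxiran-2-yl]-[2,4,6-tris(methoxymethoxy)-3,5-bis(3-methylbut-2-enyl)phenyl]methanone F2, with the poly-L-leucine antipode chosen by analogy with the parent chalcone. The conditions of step 6 would then remove the acetals, and the freed ortho phenol would open the epoxide at the benzylic carbon with inversion, which leads to 12.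

Step 6. The most likely failure is acid-promoted addition of the freed ortho phenols to the prenyl double bonds (chroman formation), competing with acetal cleavage and ring closure. Further risks are incomplete convergence to the trans isomer and loss of the C3 configuration by tautomerisation of the quinone methide stage towards an enol of the ketone. The fallback sets out from 9 and returns at 12. ZnBr2 and n-PrSH in CH2Cl2 at 0 °C, a fast aprotic acetal cleavage, should remove the four protecting groups and exchange the benzylic hydroxyl for a thioether. The expected product is (2S)-2-hydroxy-3-(4-hydroxyphenyl)-3-(propylsulfanyl)-1-[2,4,6-trihydroxy-3,5-bis(3-methylbut-2-enyl)phenyl]propan-1-one F3, as a mixture of epimers at the sulfur-bearing carbon. The descriptor at C2 changes only because sulfur raises the priority of the neighbouring carbon. AgBF4 in CH2Cl2 at 0 °C would then activate the thioether, and the ortho phenol would close ring C to 12 without any hot protic acid.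

Step 3. The most likely failure is addition of the enolate to the sulfonimine by-product, or a second oxidation after proton exchange between product and enolate. Methyl ketone enolates are the least hindered and most prone to both. The fallback sets out from 4 and returns at 6. PhI(OAc)2 with KOH in MeOH (0 °C to rt), a hypervalent-iodine α-hydroxylation that tolerates isolated alkenes, should give 2,2-dimethoxy-2-[2,4,6-tris(methoxymethoxy)-3,5-bis(3-methylbut-2-enyl)phenyl]ethanol F4. Brief treatment with pyridinium p-toluenesulfonate in wet acetone should hydrolyse the ketal, which is far more labile than the aryl acetals, to 6.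

Step 1. The most likely failure is over-alkylation (geminal dialkylation with loss of aromaticity) and O-prenylation, because the mono- and di-prenylated phenoxides are as nucleophilic as the starting one. The fallback sets out from 1 and returns at 3. A Friedel–Crafts prenylation of 1 with 2-methylbut-3-en-2-ol and BF3·OEt2 in dioxane at rt works on the neutral phenol, where geminal alkylation cannot lead to a stable product, and should give 3 directly. This fallback makes no compound outside the list, which is recorded as F0.

## Further compounds

F1 | step 5 | (E)-3-[4-(methoxymethoxy)phenyl]-1-[2,4,6-tris(methoxymethoxy)-3,5-bis(3-methylbut-2-enyl)phenyl]prop-2-en-1-one | CC(C)=CCc1c(OCOC)c(CC=C(C)C)c(OCOC)c(C(=O)/C=C/c2ccc(OCOC)cc2)c1OCOC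
F2 | step 5 | [(2R,3S)-3-[4-(methoxymethoxy)phenyl]oxiran-2-yl]-[2,4,6-tris(methoxymethoxy)-3,5-bis(3-methylbut-2-enyl)phenyl]methanone | CC(C)=CCc1c(OCOC)c(CC=C(C)C)c(OCOC)c(C(=O)[C@@H]2O[C@H]2c3ccc(OCOC)cc3)c1OCOC
F3 | step 6 | (2S)-2-hydroxy-3-(4-hydroxyphenyl)-3-(propylsulfanyl)-1-[2,4,6-trihydroxy-3,5-bis(3-methylbut-2-enyl)phenyl]propan-1-one (both epimers at C3) | CC(C)=CCc1c(O)c(CC=C(C)C)c(O)c(C(=O)[C@H](O)C(SCCC)c2ccc(O)cc2)c1O
F4 | step 3 | 2,2-dimethoxy-2-[2,4,6-tris(methoxymethoxy)-3,5-bis(3-methylbut-2-enyl)phenyl]ethanol | CC(C)=CCc1c(OCOC)c(CC=C(C)C)c(OCOC)c(C(OC)(OC)CO)c1OCOC
F0 | step 1 | none | none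
A1 | alternative 1 | (2R,3R)-3,5,7-tris(methoxymethoxy)-2-[4-(methoxymethoxy)phenyl]-6,8-bis(3-methylbut-2-enyl)-2,3-dihydrochromen-4-one | CC(C)=CCc1c(OCOC)c(CC=C(C)C)c2c(c1OCOC)C(=O)[C@H](OCOC)[C@@H](c1ccc(OCOC)cc1)O2
A2 | alternative 1 | 3,5-bis(methoxymethoxy)-2,4-bis(3-methylbut-2-enyl)-6-(trimethylsilyl)phenyl trifluoromethanesulfonate | CC(C)=CCc1c(OS(=O)(=O)C(F)(F)F)c([Si](C)(C)C)c(OCOC)c(CC=C(C)C)c1OCOC
A3 | alternative 1 | methyl (2R,3R)-3-hydroxy-2-(methoxymethoxy)-3-[4-(methoxymethoxy)phenyl]propanoate | COC(=O)[C@H](OCOC)[C@@H](c1ccc(OCOC)cc1)O
A4 | alternative 2 | (2R,3R)-5,7-dihydroxy-3-(methoxymethoxy)-2-[4-(methoxymethoxy)phenyl]-6,8-bis(3-methylbut-2-enyl)-2,3-dihydrochromen-4-one | CC(C)=CCc1c(O)c(CC=C(C)C)c2c(c1O)C(=O)[C@H](OCOC)[C@@H](c1ccc(OCOC)cc1)O2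
A5 | alternative 2 | (2R,3R)-3-(methoxymethoxy)-2-[4-(methoxymethoxy)phenyl]-5,7-bis(2-methylbut-3-en-2-yloxy)-2,3-dihydrochromen-4-one | C=CC(C)(C)Oc1cc2c(c(OC(C)(C)C=C)c1)C(=O)[C@H](OCOC)[C@@H](c1ccc(OCOC)cc1)O2
A6 | alternative 3 | (2R,3R)-3-hydroxy-5,7-bis(methoxymethoxy)-2-[4-(methoxymethoxy)phenyl]-6,8-bis(3-methylbut-2-enyl)-2,3-dihydrochromen-4-one | CC(C)=CCc1c(OCOC)c(CC=C(C)C)c2c(c1OCOC)C(=O)[C@H](O)[C@@H](c1ccc(OCOC)cc1)O2
A7 | alternative 3 | 2,4-bis(methoxymethoxy)-6-[1-[4-(methoxymethoxy)phenyl]-2-oxoethoxy]-3,5-bis(3-methylbut-2-enyl)benzaldehyde (racemic at the ether carbon) | CC(C)=CCc1c(OCOC)c(CC=C(C)C)c(OC(C=O)c2ccc(OCOC)cc2)c(C=O)c1OCOC
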